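Ring B is cut at C9–C10 and C7–C8. The tetrasubstituted C8=C9 alkene is treated as a former alkyne and the C6 oxygen, para to C9, as a silyl enol ether, so that a [4+2] addition of the 2-silyloxydiene C7=C6–C5=C10 (ring A of β-cyclocitral carrying an enol-silylated acetyl group) to methyl but-2-ynoate closes ring B, creates quaternary C10 and installs C17 and C11 on C8=C9 in one operation. The masked C6 ketone then steers the trans ring fusion, α-face hydroxylation at C7 and α-face hydride delivery at C6, while C11 is extended through a vinyl group, hydroboration and Suzuki–Miyaura coupling with a Z iodobutenol.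

Key step: step 4

Remark: labdane numbering is used (C1–C5 and C10 ring A; C5–C10 ring B; C11–C16 side chain; C17 on C8; C18 and C19 on C4; C20 on C10; β = face of C20); the sense of induction in step 4 cannot be predicted with confidence, so the (S)-catalyst is written and its antipode is taken if a pilot run shows the opposite sense; changes of the CIP letter at C10 between intermediates are formal, the spatial arrangement being the same throughout.

Step 1
Reactants: 1 β-cyclocitral
Product: 2 1-(2,6,6-trimethylcyclohex-1-en-1-yl)ethan-1-ol (racemic)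
Conditions: MeMgBr, THF, 0 °C → rt; aq. NH4Cl
Reagents that add atoms: methylmagnesium bromide, C[Mg]Br
Why: Grignard 1,2-addition to the hindered, non-enolisable aldehyde gives the secondary allylic alcohol, whose carbinol stereocenter forms as a racemate and is erased in step 2.

Step 2
Reactants: 2 1-(2,6,6-trimethylcyclohex-1-en-1-yl)ethan-1-ol
Product: 3 1-(2,6,6-trimethylcyclohex-1-en-1-yl)ethan-1-one
Conditions: Dess–Martin periodinane, NaHCO3, CH2Cl2, 0 °C → rt
Reagents that add atoms: none
Why: Dess–Martin oxidation converts the secondary allylic alcohol into the methyl ketone under buffered, neutral conditions that leave the tetrasubstituted alkene untouched and create no stereocenter.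

Step 3
Reactants: 3 1-(2,6,6-trimethylcyclohex-1-en-1-yl)ethan-1-one
Product: 5 tert-butyldimethyl{[1-(2,6,6-trimethylcyclohex-1-en-1-yl)ethenyl]oxy}silane, via potassium enolate 4 (not isolated)
Conditions: KN(SiMe3)2, THF, −78 °C; TBSCl, −78 → 0 °C
Reagents that add atoms: potassium bis(trimethylsilyl)amide (potassium in 4 only), [K+].C[Si](C)(C)[N-][Si](C)(C)C; tert-butyldimethylsilyl chloride, CC(C)(C)[Si](C)(C)Cl
Why: Kinetic deprotonation of the twisted enone by the bulky amide occurs at the acetyl methyl group and O-silylation of the potassium enolate gives the cross-conjugated 2-silyloxydiene C7=C6–C5=C10 (silyl enol ether formation), with no stereocenter formed.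

Step 4
Reactants: 5 tert-butyldimethyl{[1-(2,6,6-trimethylcyclohex-1-en-1-yl)ethenyl]oxy}silane; 6 methyl but-2-ynoate
Product: 7 methyl (10S)-6-(tert-butyldimethylsilyloxy)-12,13,14,15,16-pentanorlabda-5,8-dien-11-oate
Conditions: (S)-3,3-diphenyl-1-(2-methylphenyl)tetrahydro-1H,3H-pyrrolo[1,2-c][1,3,2]oxazaborole (20 mol %), HNTf2 (16 mol %), CH2Cl2, −60 → −20 °C
Reagents that add atoms: none
Why: Proposed new method: the triflimide-activated oxazaborolidinium ion binds the ester carbonyl of 6, the silyl enol ether terminus C7 of 5 attacks the methyl-bearing alkyne carbon (C8) and the ester-bearing carbon C9 then bonds to C10, either in one asynchronous [4+2] event or as a Mukaiyama–Michael addition followed by collapse of the boron allenolate onto the silyloxyallyl cation. The closest known reaction types are chiral boron Lewis acid-catalysed enantioselective Diels–Alder additions of dienes to acetylenic aldehydes and ketones and of 2-silyloxybutadienes to acrylate esters, and uncatalysed additions of 2-vinyl-1,3,3-trimethylcyclohexenes to acetylenic esters; an ynoate combined with a twisted, fully substituted diene terminus has not been shown. Ring B closes as a six-membered carbocycle by intermolecular [4+2] cycloaddition, the second bond (C9–C10) forming in a 6-endo-trig sense at the allyl cation terminus if the path is stepwise. The only new stereocenter, quaternary C10, is under catalyst control: the chiral boron complex screens one side of the ester plane and its bulk keeps ring A away from the carbonyl group, so that one enantioface of C5=C10 is offered to C9. The step needs para regioselectivity, six- over four-membered ring closure and enantioface selectivity; the donor oxygen on C6 and the acceptor on C9 secure the first, reversible opening of any cyclobutene adduct under the Lewis acid should feed the second, and the quaternary C10 excludes aromatisation of the 1,4-diene.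

Step 5
Reactants: 7 methyl (10S)-6-(tert-butyldimethylsilyloxy)-12,13,14,15,16-pentanorlabda-5,8-dien-11-oate
Product: 8 (10R)-6-(tert-butyldimethylsilyloxy)-12,13,14,15,16-pentanorlabda-5,8-dien-11-ol
Conditions: iBu2AlH, CH2Cl2, −78 → 0 °C; aq. potassium sodium tartrate
Reagents that add atoms: none
Why: Hydride reduction of the conjugated ester by iBu2AlH goes through to the primary allylic alcohol and leaves the silyl enol ether and C10 untouched, the tartrate work-up avoiding acid (ester reduction).

Step 6
Reactants: 8 (10R)-6-(tert-butyldimethylsilyloxy)-12,13,14,15,16-pentanorlabda-5,8-dien-11-ol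
Product: 9 (10S)-6-(tert-butyldimethylsilyloxy)-12,13,14,15,16-pentanorlabda-5,8-dien-11-al
Conditions: MnO2, CH2Cl2, rt
Reagents that add atoms: none
Why: MnO2 oxidises primary allylic alcohols to enals under neutral heterogeneous conditions, so the silyl enol ether survives and no stereocenter is touched (allylic alcohol oxidation).

Step 7
Reactants: 9 (10S)-6-(tert-butyldimethylsilyloxy)-12,13,14,15,16-pentanorlabda-5,8-dien-11-al
Product: 10 (10R)-6-(tert-butyldimethylsilyloxy)-13,14,15,16-tetranorlabda-5,8,11-triene
Conditions: Ph3PCH3Br, KOtBu, THF, 0 °C; then 9, −78 → 0 °C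
Reagents that add atoms: methyltriphenylphosphonium bromide, [Br-].C[P+](c1ccccc1)(c1ccccc1)c1ccccc1
Why: Wittig methylenation of the hindered enal by the non-stabilised ylide adds C12 as a terminal vinyl group in an aprotic medium that the silyl enol ether tolerates, with no stereocenter formed.

Step 8
Reactants: 11 but-2-yn-1-ol
Product: 13 (Z)-3-iodobut-2-en-1-ol, via cyclic alkenylalanate 12 (not isolated)
Conditions: NaAlH2(OCH2CH2OMe)2, THF, 0 °C → rt; I2, THF, −78 °C
Reagents that add atoms: sodium bis(2-methoxyethoxy)aluminium dihydride (aluminium, sodium and alkoxy groups in 12 only), [Na+].COCCO[AlH2-]OCCOC; iodine, II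
Why: Alkoxide-directed trans-hydroalumination of the propargylic alcohol places aluminium on C3 in a five-membered alanate and iodinolysis of the C–Al bond with retention gives the Z vinyl iodide (iodine cis to CH2OH), which fixes the later C13=C14 geometry (hydroalumination–iodination).

Step 9
Reactants: 10 (10R)-6-(tert-butyldimethylsilyloxy)-13,14,15,16-tetranorlabda-5,8,11-triene; 13 (Z)-3-iodobut-2-en-1-ol
Product: 15 (10R,13Z)-6-(tert-butyldimethylsilyloxy)labda-5,8,13-trien-15-ol, via B-alkyl-9-BBN borane 14 (not isolated)
Conditions: 9-BBN-H, THF, 0 °C → rt; then 13, PdCl2(dppf) (5 mol %; dppf = 1,1'-bis(diphenylphosphino)ferrocene), AsPh3, Cs2CO3, DMF/H2O, rt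
Reagents that add atoms: 9-borabicyclo[3.3.1]nonane (boron in 14 only), B1C2CCCC1CCC2
Why: 9-BBN adds to the only monosubstituted alkene with boron on terminal C12 (anti-Markovnikov hydroboration, the tetrasubstituted alkenes being inert) and the B-alkyl Suzuki–Miyaura coupling joins C12 to C13 with retention of the Z geometry and tolerance of the free hydroxyl, no stereocenter being formed.

Step 10
Reactants: 15 (10R,13Z)-6-(tert-butyldimethylsilyloxy)labda-5,8,13-trien-15-ol
Product: 16 (5S,10S,13Z)-15-hydroxylabda-8,13-dien-6-one
Conditions: Bu4NF, AcOH, THF, 0 °C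
Reagents that add atoms: none
Why: Fluoride cleaves the Si–O bond of the enol ether and the enolate is protonated at C5 on the α face, away from the axial methyl groups on C10 and C4, which should give the trans-fused ketone that is also expected to be the more stable epimer, the acetic acid buffer suppressing migration of C8=C9 into conjugation (desilylation–ketonisation).

Step 11
Reactants: 16 (5S,10S,13Z)-15-hydroxylabda-8,13-dien-6-one
Product: 18 (5S,7S,10S,13Z)-7,15-dihydroxylabda-8,13-dien-6-one (7α-OH), via dipotassium alkoxide-dienolate 17 (not isolated)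
Conditions: KN(SiMe3)2 (2.2 equiv), THF, −78 °C; 2-(phenylsulfonyl)-3-phenyloxaziridine, −78 °C; AcOH
Reagents that add atoms: potassium bis(trimethylsilyl)amide (potassium in 17 only), [K+].C[Si](C)(C)[N-][Si](C)(C)C; 2-(phenylsulfonyl)-3-phenyloxaziridine, O=S(=O)(c1ccccc1)N1OC1c1ccccc1
Why: After the hydroxyl is deprotonated, the bulky base removes the accessible allylic C7 proton and not the C5 methine flanked by two quaternary carbons, and the dienolate is hydroxylated at its α carbon C7 by axial attack on the α face, opposite the C10 methyl, which should set 7α-OH without epoxidising C8=C9 or C13=C14 (enolate oxidation by an N-sulfonyloxaziridine).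

Step 12
Reactants: 18 (5S,7S,10S,13Z)-7,15-dihydroxylabda-8,13-dien-6-one
Product: 19 (5S,7S,10S,13Z)-6-oxolabda-8,13-diene-7,15-diyl diacetate (7α-OAc)
Conditions: Ac2O, pyridine, DMAP (cat.), CH2Cl2, 0 °C
Reagents that add atoms: acetic anhydride, CC(=O)OC(C)=O
Why: DMAP-catalysed acylation esterifies the primary allylic C15 hydroxyl and the secondary C7 hydroxyl in one operation with retention at C7, the short reaction at 0 °C limiting enolisation of the α-acetoxy ketone.

Step 13
Reactants: 19 (5S,7S,10S,13Z)-6-oxolabda-8,13-diene-7,15-diyl diacetate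
Product: 20 (5S,6S,7S,10S,13Z)-6-hydroxylabda-8,13-diene-7,15-diyl diacetate (6β-OH; 7α-OAc; CNP0415913.2)
Conditions: NaBH4, CeCl3·7H2O, MeOH, −40 °C
Reagents that add atoms: none
Why: Borohydride delivers hydride to the C6 ketone from the α face because the β face is shielded by the two syn-axial methyl groups on C4 and C10, which should give the axial 6β-alcohol trans to the 7α-acetate, while CeCl3 and low temperature keep both acetates in place (Luche-type ketone reduction).

Compound list
1 | β-cyclocitral (2,6,6-trimethylcyclohex-1-ene-1-carbaldehyde) | CC1=C(C=O)C(C)(C)CCC1 | starting material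
2 | 1-(2,6,6-trimethylcyclohex-1-en-1-yl)ethan-1-ol (racemic) | CC(O)C1=C(C)CCCC1(C)C | intermediate
3 | 1-(2,6,6-trimethylcyclohex-1-en-1-yl)ethan-1-one | CC(=O)C1=C(C)CCCC1(C)C | intermediate
4 | potassium 1-(2,6,6-trimethylcyclohex-1-en-1-yl)ethen-1-olate | [K+].C=C([O-])C1=C(C)CCCC1(C)C | intermediate
5 | tert-butyldimethyl{[1-(2,6,6-trimethylcyclohex-1-en-1-yl)ethenyl]oxy}silane | C=C(O[Si](C)(C)C(C)(C)C)C1=C(C)CCCC1(C)C | intermediate
6 | methyl but-2-ynoate | CC#CC(=O)OC | starting material
7 | methyl (10S)-6-(tert-butyldimethylsilyloxy)-12,13,14,15,16-pentanorlabda-5,8-dien-11-oate (= methyl (8aS)-4-[(tert-butyldimethylsilyl)oxy]-2,5,5,8a-tetramethyl-3,5,6,7,8,8a-hexahydronaphthalene-1-carboxylate) | COC(=O)C1=C(C)CC(O[Si](C)(C)C(C)(C)C)=C2C(C)(C)CCC[C@]12C | intermediate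
8 | (10R)-6-(tert-butyldimethylsilyloxy)-12,13,14,15,16-pentanorlabda-5,8-dien-11-ol | OCC1=C(C)CC(O[Si](C)(C)C(C)(C)C)=C2C(C)(C)CCC[C@]12C | intermediate
9 | (10S)-6-(tert-butyldimethylsilyloxy)-12,13,14,15,16-pentanorlabda-5,8-dien-11-al | O=CC1=C(C)CC(O[Si](C)(C)C(C)(C)C)=C2C(C)(C)CCC[C@]12C | intermediate
10 | (10R)-6-(tert-butyldimethylsilyloxy)-13,14,15,16-tetranorlabda-5,8,11-triene | C=CC1=C(C)CC(O[Si](C)(C)C(C)(C)C)=C2C(C)(C)CCC[C@]12C | intermediate
11 | but-2-yn-1-ol | CC#CCO | starting material
12 | sodium 2,2-bis(2-methoxyethoxy)-3-methyl-2,5-dihydro-1,2-oxaaluminol-2-uide (cyclic alkenylalanate) | CC1=CCO[Al-]1(OCCOC)OCCOC.[Na+] | intermediate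
13 | (Z)-3-iodobut-2-en-1-ol | C/C(I)=C/CO | intermediate
14 | 9-[(10R)-6-(tert-butyldimethylsilyloxy)-13,14,15,16-tetranorlabda-5,8-dien-12-yl]-9-borabicyclo[3.3.1]nonane | C1CC2CCCC(C1)B2CCC1=C(C)CC(O[Si](C)(C)C(C)(C)C)=C2C(C)(C)CCC[C@]12C | intermediate
15 | (10R,13Z)-6-(tert-butyldimethylsilyloxy)labda-5,8,13-trien-15-ol | OC/C=C(/C)CCC1=C(C)CC(O[Si](C)(C)C(C)(C)C)=C2C(C)(C)CCC[C@]12C | intermediate
16 | (5S,10S,13Z)-15-hydroxylabda-8,13-dien-6-one (trans-fused; H5 α) | OC/C=C(/C)CCC1=C(C)CC(=O)[C@H]2C(C)(C)CCC[C@]12C | intermediate
17 | dipotassium salt of 16 (C15 alkoxide; C6=C7 dienolate) | [K+].[K+].[O-]C/C=C(/C)CCC1=C(C)C=C([O-])[C@H]2C(C)(C)CCC[C@]12C | intermediate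
18 | (5S,7S,10S,13Z)-7,15-dihydroxylabda-8,13-dien-6-one (7α-OH) | OC/C=C(/C)CCC1=C(C)[C@H](O)C(=O)[C@H]2C(C)(C)CCC[C@]12C | intermediate
19 | (5S,7S,10S,13Z)-6-oxolabda-8,13-diene-7,15-diyl diacetate (7α-OAc) | CC(=O)OC/C=C(/C)CCC1=C(C)[C@H](OC(C)=O)C(=O)[C@H]2C(C)(C)CCC[C@]12C | intermediate
20 | (5S,6S,7S,10S,13Z)-6-hydroxylabda-8,13-diene-7,15-diyl diacetate (6β-OH; 7α-OAc) | CC(=O)OC/C=C(/C)CCC1=C(C)[C@H](OC(C)=O)[C@@H](O)[C@H]2C(C)(C)CCC[C@]12C | target

Total step count: 13. Longest linear sequence: 12 steps (steps 1–7 and 9–13 from β-cyclocitral); step 8 is the one-step side branch.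

Steps most likely to fail

1. Step 4 (key step, new method). The catalyst may fail to tell apart the two faces of the twisted C5=C10 terminus. Turnover with the β-methyl ynoate may also be slow, closure may divert to a four-membered ring, or the diene may be protodesilylated. Fallback with known chemistry, setting out from 5 and rejoining the route at 8: but-2-ynoic acid is esterified with (−)-menthol (DCC, DMAP) to give (1R,2S,5R)-menthyl but-2-ynoate F1. Compound 5 and F1 are then heated without catalyst (toluene, sealed tube, about 160 °C, trace of Et3N), the classical thermal Diels–Alder addition of a 2-silyloxydiene to an acetylenic ester. No induction is assumed; both C10 epimers should form as diastereomeric esters, the (10S) menthyl ester adduct F2 and the (10R) menthyl ester adduct F3, and these are separated by chromatography or crystallisation. F2 is reduced with iBu2AlH under the conditions of step 5, which releases the auxiliary and gives 8.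

2. Step 11. The oxidant may approach the dienolate from the β face, or deprotonation and attack may not be confined to C7. Fallback, setting out from 16 and rejoining at 19: if the β-face product prevails, the 7β-hydroxy ketone F4 is carried on instead of being discarded. Mitsunobu esterification with acetic acid (PPh3, diisopropyl azodicarboxylate, THF, 0 °C) inverts C7 by SN2 displacement and esterifies the primary C15 hydroxyl in the same flask. The C7 configuration then rests on inversion and not on the facial preference of the oxidation, and the product is 19.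

3. Step 13. The polar C7 acetoxy group may draw part of the hydride to the β face, and the basic borohydride medium may epimerise C7 or cleave an acetate. Fallback, setting out from 18 and rejoining at 20: the order of the last two operations is reversed. The free 7α-hydroxyl of 18 directs internal hydride delivery from Me4NBH(OAc)3 (MeCN/AcOH, −20 °C) to the α face of C6, giving the 6β,7α,15-triol F5. Acetylation with Ac2O in pyridine at 0 °C without DMAP then esterifies the primary C15 and the allylic C7 hydroxyls. The axial 6β-hydroxyl, flanked by the syn-axial methyl groups on C4 and C10, should remain free, giving 20.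

Further compounds
F1 | step 4 | (1R,2S,5R)-menthyl but-2-ynoate | C[C@@H]1CC[C@H]([C@@H](C1)OC(=O)C#CC)C(C)C
F2 | step 4 | (1R,2S,5R)-menthyl (10S)-6-(tert-butyldimethylsilyloxy)-12,13,14,15,16-pentanorlabda-5,8-dien-11-oate | C[C@@H]1CC[C@H]([C@@H](C1)OC(=O)C2=C(C)CC(O[Si](C)(C)C(C)(C)C)=C3C(C)(C)CCC[C@]23C)C(C)C
F3 | step 4 | (1R,2S,5R)-menthyl (10R)-6-(tert-butyldimethylsilyloxy)-12,13,14,15,16-pentanorlabda-5,8-dien-11-oate | C[C@@H]1CC[C@H]([C@@H](C1)OC(=O)C2=C(C)CC(O[Si](C)(C)C(C)(C)C)=C3C(C)(C)CCC[C@@]23C)C(C)C
F4 | step 11 | (5S,7R,10S,13Z)-7,15-dihydroxylabda-8,13-dien-6-one (7β-OH) | OC/C=C(/C)CCC1=C(C)[C@@H](O)C(=O)[C@H]2C(C)(C)CCC[C@]12C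
F5 | step 13 | (5S,6S,7S,10S,13Z)-labda-8,13-diene-6,7,15-triol (6β-OH; 7α-OH) | OC/C=C(/C)CCC1=C(C)[C@H](O)[C@@H](O)[C@H]2C(C)(C)CCC[C@]12C
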